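**Strategy.** The chroman is cut across ring C at C3–C4 and O1–C2. Ring C holds the phenolic O1 and the benzylic C4 of ring A, which are the two ends of an ortho-quinone methide, and they are bridged by C2 and by the stereogenic C3 that carries ring B. A carbene-catalysed annulation of that quinone methide (released by fluoride from an O-silyl benzyl bromide) with the azolium enolate of a ring-B arylacetyl imidazole therefore builds ring C as a lactone and sets C3 in one operation. Ring B travels as a MOM-masked para-methoxyphenol, so that the quinone is unveiled last without touching electron-rich ring A.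

Key step: step 8

Remark (ring-B design): ring A is a 1,2,4-trioxygenated arene with a para-dialkoxy pair (O1/6-OMe) and should be at least as easily oxidised by (NH4)2Ce(NO3)6 as a 1,2,3,4-tetramethoxyarene; the C2' oxygen of ring B (a future quinone carbonyl) is therefore carried as a MOM ether, which also directs the lithiation, and the quinone is made from the free para-methoxyphenol with PhI(OAc)2.

Assumption (sense of induction): the (5aS,10bR) triazolium salt is taken to deliver the quinone methide to the Si face of the enolate carbon; if a test run shows the opposite sense, the (5aR,10bS) antipode is used.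

Remark (starting material): 2,3,4-trimethoxyphenol is a catalogue compound; it is otherwise one Dakin oxidation away from 2,3,4-trimethoxybenzaldehyde.

**Step 1**
Reactants: 1 2,3,4-trimethoxyphenol
Product: 2 1-(methoxymethoxy)-2,3,4-trimethoxybenzene
Conditions: MOMCl, i-Pr2NEt, CH2Cl2, 0 °C → rt
Reagents that add atoms: chloromethyl methyl ether, COCCl
Why: O-alkylation of the phenol (MOM protection) masks the oxygen that becomes a quinone carbonyl and installs the stronger of the two ortho-directing groups.

**Step 2**
Reactants: 2 1-(methoxymethoxy)-2,3,4-trimethoxybenzene; 3 ethylene oxide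
Product: 5 2-[2-(methoxymethoxy)-3,4,5-trimethoxyphenyl]ethan-1-ol, via aryllithium 4 (not isolated)
Conditions: n-BuLi, THF, 0 °C; then ethylene oxide (THF solution), 0 °C → rt
Reagents that add atoms: none
Why: Directed ortho-metalation places lithium beside the chelating OMOM group in preference to the position beside OMe, and the aryllithium opens the epoxide by SN2 to the 2-arylethanol.

**Step 3**
Reactants: 5 2-[2-(methoxymethoxy)-3,4,5-trimethoxyphenyl]ethan-1-ol
Product: 6 [2-(methoxymethoxy)-3,4,5-trimethoxyphenyl]acetic acid
Conditions: TEMPO (2,2,6,6-tetramethylpiperidin-1-oxyl, cat.), NaOCl (cat.), NaClO2, MeCN/phosphate buffer pH 6.7, 35 °C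
Reagents that add atoms: sodium chlorite, [Na+].[O-]Cl=O
Why: Oxoammonium oxidation to the aldehyde and in situ chlorite (Pinnick-type) oxidation to the acid run near neutral pH, where the MOM acetal survives and the merely catalytic hypochlorite limits chlorination of the electron-rich ring.

**Step 4**
Reactants: 6 [2-(methoxymethoxy)-3,4,5-trimethoxyphenyl]acetic acid
Product: 7 1-{[2-(methoxymethoxy)-3,4,5-trimethoxyphenyl]acetyl}-1H-imidazole
Conditions: CDI, THF, rt
Reagents that add atoms: 1,1'-carbonyldiimidazole, O=C(n1ccnc1)n1ccnc1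
Why: Acid activation by CDI (acyl imidazole formation) proceeds under neutral conditions with loss of CO2 and imidazole and gives the isolable acyl donor that the carbene needs.

**Step 5**
Reactants: 8 2-hydroxy-4,5-dimethoxybenzaldehyde
Product: 9 2-[(tert-butyldimethylsilyl)oxy]-4,5-dimethoxybenzaldehyde
Conditions: TBSCl, imidazole, DMF, rt
Reagents that add atoms: tert-butyldimethylsilyl chloride, CC(C)(C)[Si](C)(C)Cl
Why: Imidazole-promoted silylation of the phenol installs the fluoride-labile trigger for the later quinone methide release.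

**Step 6**
Reactants: 9 2-[(tert-butyldimethylsilyl)oxy]-4,5-dimethoxybenzaldehyde
Product: 10 {2-[(tert-butyldimethylsilyl)oxy]-4,5-dimethoxyphenyl}methanol
Conditions: NaBH4, MeOH, 0 °C
Reagents that add atoms: none
Why: Borohydride reduction of the aldehyde in a protic solvent at low temperature protonates the benzylic alkoxide before it can take over the silyl group from the neighbouring phenol oxygen.

**Step 7**
Reactants: 10 {2-[(tert-butyldimethylsilyl)oxy]-4,5-dimethoxyphenyl}methanol
Product: 11 tert-butyl[2-(bromomethyl)-4,5-dimethoxyphenoxy]dimethylsilane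
Conditions: CBr4, PPh3, CH2Cl2, 0 °C; short silica plug, used at once
Reagents that add atoms: carbon tetrabromide, BrC(Br)(Br)Br
Why: The Appel reaction converts the benzylic alcohol into the bromide under neutral, acid-free conditions that leave the aryl silyl ether intact, and the donor-activated bromide is taken on without storage.

**Step 8**
Reactants: 7 1-{[2-(methoxymethoxy)-3,4,5-trimethoxyphenyl]acetyl}-1H-imidazole; 11 tert-butyl[2-(bromomethyl)-4,5-dimethoxyphenoxy]dimethylsilane
Product: 14 (3S)-6,7-dimethoxy-3-[2-(methoxymethoxy)-3,4,5-trimethoxyphenyl]chroman-2-one, via ortho-quinone methide 12 (not isolated), via azolium enolate 13 (not isolated)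
Conditions: (5aS,10bR)-2-(2,4,6-trimethylphenyl)-5a,10b-dihydro-4H,6H-indeno[2,1-b][1,2,4]triazolo[4,3-d][1,4]oxazin-2-ium tetrafluoroborate (15 mol %), CsF, 18-crown-6, 4 Å MS, THF, −20 °C, 11 in excess; AcOH quench
Reagents that add atoms: none
Why: Fluoride removes the silyl group of 11 and the electron-rich phenoxide expels bromide to give quinone methide 12, while the free carbene displaces imidazole from 7 and the acyl azolium, acidified by ring B, is deprotonated to enolate 13; conjugate addition of the enolate carbon to the exocyclic methylene forms C3–C4 and rearomatises ring A, and the phenoxide then acylates at the acyl azolium to form O1–C2 and free the carbene. The closest known reaction type is the carbene-catalysed formal [4+2] (hetero-Diels–Alder type) annulation of fluoride-generated ortho-quinone methides with acyl imidazole-derived azolium enolates, which gives 3-substituted 3,4-dihydrocoumarins. Ring C closes by 6-exo-trig addition of O1 to the acyl azolium carbonyl followed by loss of the carbene (lactonisation). C3, the only new stereocentre, is set in the C–C bond formation by the chiral carbene, whose indane-fused backbone and N-aryl group shield one enolate face so that 12 adds to the Si face of the enolate carbon and the (S)-lactone results. The step needs enantioface selectivity, C- over O-alkylation and no later epimerisation of the acidic C3–H: the methylene terminus of 12 is its only soft electrophilic site and creates no second stereocentre, the ortho-OMOM group twists ring B out of conjugation and lowers the acidity of C3–H, and low temperature plus the acetic acid quench limit fluoride-mediated enolisation.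

**Step 9**
Reactants: 14 (3S)-6,7-dimethoxy-3-[2-(methoxymethoxy)-3,4,5-trimethoxyphenyl]chroman-2-one
Product: 15 2-{(2S)-3-hydroxy-2-[2-(methoxymethoxy)-3,4,5-trimethoxyphenyl]propyl}-4,5-dimethoxyphenol
Conditions: LiAlH4, THF, −20 → 0 °C
Reagents that add atoms: none
Why: Hydride reduction of the activated aryl lactone to the phenol–primary alcohol should be much faster than enolisation and reduces the transient aldehyde at once, so C3 keeps its configuration and is no longer acidic afterwards.

**Step 10**
Reactants: 15 2-{(2S)-3-hydroxy-2-[2-(methoxymethoxy)-3,4,5-trimethoxyphenyl]propyl}-4,5-dimethoxyphenol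
Product: 16 (3S)-6,7-dimethoxy-3-[2-(methoxymethoxy)-3,4,5-trimethoxyphenyl]chroman
Conditions: PPh3, DIAD, THF, 0 °C → rt
Reagents that add atoms: none
Why: Intramolecular Mitsunobu etherification (6-exo-tet attack of the only free phenol on the activated primary carbon) recloses ring C without involving the stereocentre.

**Step 11**
Reactants: 16 (3S)-6,7-dimethoxy-3-[2-(methoxymethoxy)-3,4,5-trimethoxyphenyl]chroman
Product: 17 6-[(3S)-6,7-dimethoxychroman-3-yl]-2,3,4-trimethoxyphenol
Conditions: HCl (conc., cat.), MeOH, 40 °C
Reagents that add atoms: none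
Why: Acid-catalysed methanolysis of the MOM acetal frees the ring-B phenol while methyl ethers, the chroman ether and the non-acidic C3 are untouched.

**Step 12**
Reactants: 17 6-[(3S)-6,7-dimethoxychroman-3-yl]-2,3,4-trimethoxyphenol
Product: 18 5-[(3S)-6,7-dimethoxychroman-3-yl]-2,3-dimethoxycyclohexa-2,5-diene-1,4-dione
Conditions: PhI(OAc)2, MeCN/H2O, 0 °C
Reagents that add atoms: water, O
Why: Oxidative demethylation of a para-methoxyphenol by the λ3-iodane requires ligand exchange at a free OH, so only ring B reacts; water adds at the para carbon and the hemiketal loses methanol to give the para-quinone.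

**Compound list**

1 | 2,3,4-trimethoxyphenol | COc1ccc(O)c(OC)c1OC | starting material
2 | 1-(methoxymethoxy)-2,3,4-trimethoxybenzene | COCOc1ccc(OC)c(OC)c1OC | intermediate
3 | ethylene oxide (oxirane) | C1CO1 | starting material
4 | [2-(methoxymethoxy)-3,4,5-trimethoxyphenyl]lithium | [Li]c1cc(OC)c(OC)c(OC)c1OCOC | intermediate (not isolated)
5 | 2-[2-(methoxymethoxy)-3,4,5-trimethoxyphenyl]ethan-1-ol | OCCc1cc(OC)c(OC)c(OC)c1OCOC | intermediate
6 | [2-(methoxymethoxy)-3,4,5-trimethoxyphenyl]acetic acid | OC(=O)Cc1cc(OC)c(OC)c(OC)c1OCOC | intermediate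
7 | 1-{[2-(methoxymethoxy)-3,4,5-trimethoxyphenyl]acetyl}-1H-imidazole | O=C(Cc1cc(OC)c(OC)c(OC)c1OCOC)n1ccnc1 | intermediate
8 | 2-hydroxy-4,5-dimethoxybenzaldehyde | COc1cc(O)c(C=O)cc1OC | starting material
9 | 2-[(tert-butyldimethylsilyl)oxy]-4,5-dimethoxybenzaldehyde | COc1cc(O[Si](C)(C)C(C)(C)C)c(C=O)cc1OC | intermediate
10 | {2-[(tert-butyldimethylsilyl)oxy]-4,5-dimethoxyphenyl}methanol | COc1cc(O[Si](C)(C)C(C)(C)C)c(CO)cc1OC | intermediate
11 | tert-butyl[2-(bromomethyl)-4,5-dimethoxyphenoxy]dimethylsilane | COc1cc(CBr)c(O[Si](C)(C)C(C)(C)C)cc1OC | intermediate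
12 | 3,4-dimethoxy-6-methylidenecyclohexa-2,4-dien-1-one (ortho-quinone methide of ring A) | C=C1C=C(OC)C(OC)=CC1=O | intermediate (not isolated)
13 | (Z)-2-[2-(methoxymethoxy)-3,4,5-trimethoxyphenyl]-1-[(5aS,10bR)-2-(2,4,6-trimethylphenyl)-5a,10b-dihydro-4H,6H-indeno[2,1-b][1,2,4]triazolo[4,3-d][1,4]oxazin-2-ium-1-yl]ethen-1-olate (zwitterionic azolium enolate) | [O-]/C(=C\c1cc(OC)c(OC)c(OC)c1OCOC)c1n2c(n[n+]1-c1c(C)cc(C)cc1C)CO[C@H]1Cc3ccccc3[C@@H]21 | intermediate (not isolated)
14 | (3S)-6,7-dimethoxy-3-[2-(methoxymethoxy)-3,4,5-trimethoxyphenyl]chroman-2-one | COCOc1c([C@@H]2Cc3cc(OC)c(OC)cc3OC2=O)cc(OC)c(OC)c1OC | intermediate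
15 | 2-{(2S)-3-hydroxy-2-[2-(methoxymethoxy)-3,4,5-trimethoxyphenyl]propyl}-4,5-dimethoxyphenol | COCOc1c([C@H](Cc2cc(OC)c(OC)cc2O)CO)cc(OC)c(OC)c1OC | intermediate
16 | (3S)-6,7-dimethoxy-3-[2-(methoxymethoxy)-3,4,5-trimethoxyphenyl]chroman | COCOc1c([C@H]2COc3cc(OC)c(OC)cc3C2)cc(OC)c(OC)c1OC | intermediate
17 | 6-[(3S)-6,7-dimethoxychroman-3-yl]-2,3,4-trimethoxyphenol | COc1cc([C@H]2COc3cc(OC)c(OC)cc3C2)c(O)c(OC)c1OC | intermediate
18 | 5-[(3S)-6,7-dimethoxychroman-3-yl]-2,3-dimethoxycyclohexa-2,5-diene-1,4-dione | COC1=C(OC)C(=O)C([C@H]2COc3cc(OC)c(OC)cc3C2)=CC1=O | target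

**Step count.** Total: 12 steps. Longest linear sequence: 9 steps (steps 1–4, then 8–12); the ring-A branch (steps 5–7) joins at step 8.

**Steps most likely to fail**

Step 8. Facial selectivity in the C3–C4 bond formation may be insufficient. The finished lactone may lose configuration by fluoride- or imidazole-mediated enolisation at C3. The quinone methide may be consumed by self-dimerisation or by N-alkylation of the liberated imidazole. Fallback (auxiliary-controlled alkylation, from 6 and 11, returning at 15): acid 6 is coupled with (S)-4-benzyl-1,3-oxazolidin-2-one (t-BuCOCl, Et3N, LiCl, THF) to give (4S)-4-benzyl-3-{[2-(methoxymethoxy)-3,4,5-trimethoxyphenyl]acetyl}-1,3-oxazolidin-2-one F1. Its sodium (Z)-enolate (NaN(SiMe3)2, THF, −78 °C) is alkylated by bromide 11 on the face away from the benzyl group (Evans alkylation) to give (4S)-4-benzyl-3-[(2S)-3-{2-[(tert-butyldimethylsilyl)oxy]-4,5-dimethoxyphenyl}-2-[2-(methoxymethoxy)-3,4,5-trimethoxyphenyl]propanoyl]-1,3-oxazolidin-2-one F2. LiBH4 (THF/H2O, 0 °C) removes the auxiliary reductively to give (2S)-3-{2-[(tert-butyldimethylsilyl)oxy]-4,5-dimethoxyphenyl}-2-[2-(methoxymethoxy)-3,4,5-trimethoxyphenyl]propan-1-ol F3, and Bu4NF/AcOH in THF frees the phenol to give diol 15, from which steps 10–12 follow unchanged.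

Step 7. The benzylic bromide, activated by an ortho-silyloxy and a para-methoxy donor, may ionise during work-up or on silica. That would lead to self-condensation, hydrolysis, or premature loss of the silyl group. Fallback (a bench-stable precursor of the same quinone methide, from 10, returning at 14): alcohol 10 is acetylated (Ac2O, pyridine, cat. 4-(dimethylamino)pyridine, CH2Cl2) to {2-[(tert-butyldimethylsilyl)oxy]-4,5-dimethoxyphenyl}methyl acetate F4. Under the conditions of step 8, fluoride should desilylate F4 and the phenoxide should expel acetate by 1,4-elimination, releasing 12, which is intercepted by 13 to give lactone 14.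

Step 12. Water may add ortho instead of para to the oxidised phenol and so lead to an ortho-quinone, or the aqueous medium may allow over-oxidation or coupling that involves ring A. Fallback (trap, then hydrolyse; from 17, returning at 18): phenol 17 is oxidised with PhI(OAc)2 in MeOH at 0 °C, where methanol adds para and the product is held as the quinone monoketal 6-[(3S)-6,7-dimethoxychroman-3-yl]-2,3,4,4-tetramethoxycyclohexa-2,5-dien-1-one F5. Mild hydrolysis (aqueous oxalic acid, THF, rt) then releases quinone 18.

**Further compounds**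

F1 | step 8 | (4S)-4-benzyl-3-{[2-(methoxymethoxy)-3,4,5-trimethoxyphenyl]acetyl}-1,3-oxazolidin-2-one | COCOc1c(CC(=O)N2[C@@H](Cc3ccccc3)COC2=O)cc(OC)c(OC)c1OC
F2 | step 8 | (4S)-4-benzyl-3-[(2S)-3-{2-[(tert-butyldimethylsilyl)oxy]-4,5-dimethoxyphenyl}-2-[2-(methoxymethoxy)-3,4,5-trimethoxyphenyl]propanoyl]-1,3-oxazolidin-2-one | COCOc1c([C@H](Cc2cc(OC)c(OC)cc2O[Si](C)(C)C(C)(C)C)C(=O)N2[C@@H](Cc3ccccc3)COC2=O)cc(OC)c(OC)c1OC
F3 | step 8 | (2S)-3-{2-[(tert-butyldimethylsilyl)oxy]-4,5-dimethoxyphenyl}-2-[2-(methoxymethoxy)-3,4,5-trimethoxyphenyl]propan-1-ol | COCOc1c([C@H](Cc2cc(OC)c(OC)cc2O[Si](C)(C)C(C)(C)C)CO)cc(OC)c(OC)c1OC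
F4 | step 7 | {2-[(tert-butyldimethylsilyl)oxy]-4,5-dimethoxyphenyl}methyl acetate | CC(=O)OCc1cc(OC)c(OC)cc1O[Si](C)(C)C(C)(C)C
F5 | step 12 | 6-[(3S)-6,7-dimethoxychroman-3-yl]-2,3,4,4-tetramethoxycyclohexa-2,5-dien-1-one | COC1=C(OC)C(OC)(OC)C=C([C@H]2COc3cc(OC)c(OC)cc3C2)C1=O
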